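**Assumption:** the target is taken exactly as the SMILES is written, i.e. (3R,4S)-4-(3,4-dimethoxyphenyl)-6-hydroxy-3-(hydroxymethyl)-5-methoxy-3,4-dihydronaphthalene-2-carbaldehyde (3,4-trans, with the A-ring OMe peri to the aryl-bearing carbon).

## Retrosynthetic overview

1. Target 12 ⇐ bis-silyl ether 11 by one fluoride deprotection.
2. 11 ⇐ 2-benzylbenzaldehyde 7 + γ-silyloxy enal 10 in one light-driven, amine-catalysed formal [4+2]/dehydration. The photoenol of 7 adds to the chiral iminium of 10 (C4–C3 bond, both stereocentres), then enamine aldol condensation onto the regenerated ArCHO closes C1=C2.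
3. 7 ⇐ TIPS-vanillin by C2-selective directed ortho-metalation/iodination, then Negishi benzylation. 10 ⇐ Wittig homologation of TBSOCH2CHO.
4. Ring order: both benzene rings are purchased; the only ring formed is the dihydronaphthalene carbocycle, closed in the key step.

Numbering used below: C1(H)=C2(CHO)–C3(H)(CH2OH)–C4(H)(Ar). Atom-contributing reagents are numbered as compounds; catalysts are not.

## Route

**Step 1**
Reactants: 1 vanillin; 2 chlorotriisopropylsilane
Product: 3, 3-methoxy-4-[(triisopropylsilyl)oxy]benzaldehyde
Conditions: TIPSCl, imidazole, DMF, 0 °C → rt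
Reagents that add atoms: TIPSCl, CC(C)[Si](Cl)(C(C)C)C(C)C
Why: Standard phenol silylation; the bulky TIPS ether survives organolithiums, does not direct ortho-lithiation, and is removed by fluoride at the end.

**Step 2**
Reactants: 3; 4 iodine
Product: 5, 2-iodo-3-methoxy-4-[(triisopropylsilyl)oxy]benzaldehyde
Conditions: LiN(Me)CH2CH2NMe2, THF, −20 °C; n-BuLi (2.5 equiv), −20 → 0 °C; I2, −78 °C → rt; aq NH4Cl/Na2S2O3
Reagents that add atoms: iodine, II
Why: Comins α-amino-alkoxide directed ortho-metalation; the in-situ CH(OLi)NR2 group and the 3-OMe cooperatively direct lithium to their shared ortho carbon C2, and aqueous work-up returns the aldehyde.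

**Step 3**
Reactants: 5; 6 3,4-dimethoxybenzyl chloride
Product: 7, 2-(3,4-dimethoxybenzyl)-3-methoxy-4-[(triisopropylsilyl)oxy]benzaldehyde
Conditions: 6, Zn dust, LiCl, THF, rt (gives ArCH2ZnCl·LiCl); then 5, Pd(OAc)2 (2 mol %), SPhos (4 mol %), THF, rt
Reagents that add atoms: 3,4-dimethoxybenzyl chloride, COc1ccc(CCl)cc1OC (delivered as its benzylzinc chloride)
Why: Negishi sp2–sp3 coupling; Pd/SPhos handles the di-ortho-substituted aryl iodide, and the benzylzinc reagent cross-couples much faster than it adds to the aldehyde.

**Step 4**
Reactants: 8 (tert-butyldimethylsilyloxy)acetaldehyde; 9 (triphenylphosphoranylidene)acetaldehyde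
Product: 10, (E)-4-[(tert-butyldimethylsilyl)oxy]but-2-enal
Conditions: PhMe, 80 °C (1.05 equiv ylide)
Reagents that add atoms: (triphenylphosphoranylidene)acetaldehyde, O=CC=P(c1ccccc1)(c1ccccc1)c1ccccc1
Why: Wittig olefination with a stabilised formyl ylide gives the (E)-enal selectively.

**Step 5 (key step)**
Reactants: 7; 10 (3 equiv)
Product: 11, (3R,4S)-3-{[(tert-butyldimethylsilyl)oxy]methyl}-4-(3,4-dimethoxyphenyl)-5-methoxy-6-[(triisopropylsilyl)oxy]-3,4-dihydronaphthalene-2-carbaldehyde
Conditions: (R)-α,α-diphenylprolinol TMS ether (20 mol %; C[Si](C)(C)OC(c1ccccc1)(c1ccccc1)[C@H]1CCCN1), PhCO2H (20 mol %), degassed PhMe (0.05 M), 365 nm LED, 10–25 °C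
Reagents that add atoms: none beyond reactants 7 and 10 (H2O is lost)
Why: Proposed new method: 365 nm excitation of 7 causes 1,5-H transfer from the doubly benzylic CH2 to give the (E)-hydroxy-o-quinodimethane (aryl "out"), whose aryl-bearing terminus adds to C-β of the (E)-iminium formed from 10 and the catalyst on the Re face, anti to the CPh2OTMS group, setting C3 as R; the resulting enamine then undergoes intramolecular aldol condensation with the regenerated ArCHO to give the aryl-conjugated enal and release the catalyst, while C4 (S, trans) is set in the same C–C bond formation by an endo-type approach that places Ar and CH2OTBS anti, which is also the thermodynamically preferred trans-diaxial arrangement; the closest known reactions are the light-driven amine-catalysed β-benzylation of enals by photoenols of 2-alkylbenzophenones, the photoenolisation/Diels–Alder reaction of 2-benzylbenzaldehydes, and the amine-catalysed Michael/aldol-condensation domino of 2-(nitromethyl)benzaldehydes with enals.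

**Step 6**
Reactants: 11
Product: 12, vitekwangin B
Conditions: TBAF (3 equiv), AcOH (3 equiv), THF, 0 °C → rt
Reagents that add atoms: none
Why: Fluoride cleaves both the aryl TIPS and primary TBS ethers; acetic acid buffering protects the enal, and neither stereocentre has an acidic C–H, so both are preserved.

## Compound list

1 | vanillin (4-hydroxy-3-methoxybenzaldehyde) | COc1cc(C=O)ccc1O | starting material
2 | chlorotriisopropylsilane | CC(C)[Si](Cl)(C(C)C)C(C)C | starting material
3 | 3-methoxy-4-[(triisopropylsilyl)oxy]benzaldehyde | COc1cc(C=O)ccc1O[Si](C(C)C)(C(C)C)C(C)C | intermediate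
4 | iodine | II | starting material
5 | 2-iodo-3-methoxy-4-[(triisopropylsilyl)oxy]benzaldehyde | COc1c(I)c(C=O)ccc1O[Si](C(C)C)(C(C)C)C(C)C | intermediate
6 | 3,4-dimethoxybenzyl chloride | COc1ccc(CCl)cc1OC | starting material
7 | 2-(3,4-dimethoxybenzyl)-3-methoxy-4-[(triisopropylsilyl)oxy]benzaldehyde | COc1ccc(Cc2c(C=O)ccc(O[Si](C(C)C)(C(C)C)C(C)C)c2OC)cc1OC | intermediate
8 | (tert-butyldimethylsilyloxy)acetaldehyde | CC(C)(C)[Si](C)(C)OCC=O | starting material
9 | (triphenylphosphoranylidene)acetaldehyde | O=CC=P(c1ccccc1)(c1ccccc1)c1ccccc1 | starting material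
10 | (E)-4-[(tert-butyldimethylsilyl)oxy]but-2-enal | CC(C)(C)[Si](C)(C)OC/C=C/C=O | intermediate
11 | (3R,4S)-3-{[(tert-butyldimethylsilyl)oxy]methyl}-4-(3,4-dimethoxyphenyl)-5-methoxy-6-[(triisopropylsilyl)oxy]-3,4-dihydronaphthalene-2-carbaldehyde | COc1ccc([C@H]2c3c(ccc(O[Si](C(C)C)(C(C)C)C(C)C)c3OC)C=C(C=O)[C@@H]2CO[Si](C)(C)C(C)(C)C)cc1OC | intermediate
12 | vitekwangin B, (3R,4S)-4-(3,4-dimethoxyphenyl)-6-hydroxy-3-(hydroxymethyl)-5-methoxy-3,4-dihydronaphthalene-2-carbaldehyde | COc1ccc([C@H]2c3c(ccc(O)c3OC)C=C(C=O)[C@@H]2CO)cc1OC | target

## Step count and risks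

Total steps: 6. Longest linear sequence: 5 (steps 1 → 2 → 3 → 5 → 6).

Steps most likely to fail:

1. **Step 5 (photo-organocatalytic cascade).** Risks are a short photoenol lifetime, a racemic background cycloaddition with free enal, an exo-type approach giving the 3,4-cis isomer, and the product absorbing at 365 nm. Because C3 is catalyst-controlled and not epimerisable, any cis isomer could in principle be converged to trans by base equilibration at the doubly benzylic C4–H. Fallback: auxiliary-controlled photoenolisation/Diels–Alder of 7 with a chiral fumarate (e.g. the bis-(S)-methyl lactate ester), acid dehydration, DIBAL-H reduction of both esters, and MnO2 oxidation of only the allylic alcohol.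

2. **Step 2 (directed ortho-metalation).** Risks are C6 instead of C2 lithiation and attack on the silyl ether. Fallback: take the regiochemistry from electrophilic substitution instead: 2-nitrovanillin → reduction to the aniline → Sandmeyer iodination → TIPS protection to reach 5.

3. **Step 3 (Negishi benzylation).** Risks are benzylzinc addition to the free aldehyde, the hindered iodide and benzyl homocoupling. Fallback: drop the cross-coupling: add the C2-aryllithium from step 2 to 3,4-dimethoxybenzaldehyde to give the lactol, reduce both benzylic C–O bonds at the diaryl carbon with Et3SiH/TFA to the 2-benzylbenzyl alcohol, and reoxidise with MnO2 to 7.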